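**Plan** (isoflavan numbering: O1, C2, C3, C4, C4a, C5–C8, C8a; ring A = benzo ring, ring C = its pyran ring, ring B = the chromene)
- Cuts: the O1–C8a aryl ether of ring C; the C3–C4 bond; the C2–C3 bond (one-carbon homologation of a ring B aldehyde); the pyran ring of the ring B chromene (O–CMe2 and aryl–CH= bonds); the C6–prenyl bond.
- Enabling feature: in ring A the C7 hydroxyl is para to C4a (which carries C4), and O1 sits on C8a, ortho to C4a and meta to the C7 hydroxyl. A para-alkylphenol dearomatized at C4a to a cyclohexa-2,5-dienone therefore offers C8a as an enone β-carbon six atoms from the C2 hydroxyl. Conjugate addition and loss of the temporary C4a hydroxyl as water rebuild ring A with O1 in place, without halogen or metal at C8a.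
- Forward order: the ring B pyran is made first (propargyl ether rearrangement), then the arylacetic acid and auxiliary; ring A enters as a para-substituted phenol prenylated at one of its two equivalent ortho carbons; C3–C4 is joined by enolate alkylation; ring C closes last, before one deprotection.
- Helpers: a silyl ether on the C2 oxygen (keeps it from attacking C4a during the oxidation), the C4a hydroxyl (leaving group), a MOM ether on the ring B phenol; the C6 prenyl group steers the conjugate addition to C8a.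
- Stereochemistry: the only stereocentre, C3 (R), comes from an Evans alkylation with (R)-4-benzyloxazolidin-2-one and is not touched afterwards.

Key step: step 15

Remark: 21, 22 and 23 are carried as mixtures of epimers at C4a (23 also at C8a); both centres become sp2 carbons of ring A in step 15.

Step 1
Reactants: 1 2,4-dihydroxybenzaldehyde
Product: 2 2-hydroxy-4-(methoxymethoxy)benzaldehyde
Conditions: MOMCl (1.1 equiv), K2CO3, acetone, 0 to 23 °C
Reagents that add atoms: chloromethyl methyl ether (MOMCl), COCCl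
Why: Williamson etherification, selective for the 4-hydroxyl because the 2-hydroxyl is held in a hydrogen bond to the aldehyde and is the less acidic one.

Step 2
Reactants: 2 2-hydroxy-4-(methoxymethoxy)benzaldehyde
Product: 3 4-(methoxymethoxy)-2-[(2-methylbut-3-yn-2-yl)oxy]benzaldehyde
Conditions: 3-chloro-3-methylbut-1-yne, K2CO3, KI, CuI (cat.), acetone, reflux
Reagents that add atoms: 3-chloro-3-methylbut-1-yne, CC(C)(Cl)C#C
Why: Copper-catalysed O-propargylation of the remaining phenoxide with a tertiary propargylic chloride should give the aryl 1,1-dimethylpropargyl ether.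

Step 3
Reactants: 3 4-(methoxymethoxy)-2-[(2-methylbut-3-yn-2-yl)oxy]benzaldehyde
Product: 4 5-(methoxymethoxy)-2,2-dimethyl-2H-chromene-8-carbaldehyde
Conditions: N,N-diethylaniline, 150 °C
Reagents that add atoms: none
Why: Aromatic propargyl Claisen rearrangement to the only free ortho carbon, then enolisation, 1,5-hydrogen shift and oxa-6π electrocyclisation, should give the 2,2-dimethyl-2H-chromene with its ring oxygen next to the formyl-bearing carbon.

Step 4
Reactants: 4 5-(methoxymethoxy)-2,2-dimethyl-2H-chromene-8-carbaldehyde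
Product: 6 2-[5-(methoxymethoxy)-2,2-dimethyl-2H-chromen-8-yl]acetonitrile, via N-(1-tosylvinyl)formamide 5 (not isolated)
Conditions: TosMIC, KOt-Bu (2.2 equiv), DME, −40 °C; then MeOH, reflux
Reagents that add atoms: p-toluenesulfonylmethyl isocyanide (TosMIC), Cc1ccc(cc1)S(=O)(=O)C[N+]#[C-]
Why: van Leusen reductive cyanation, in which the TosMIC anion adds to the aldehyde, the oxazoline opens to the N-(1-tosylvinyl)formamide, and methoxide-induced deformylation with loss of sulfinate gives the one-carbon-homologated nitrile.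

Step 5
Reactants: 6 2-[5-(methoxymethoxy)-2,2-dimethyl-2H-chromen-8-yl]acetonitrile
Product: 7 2-[5-(methoxymethoxy)-2,2-dimethyl-2H-chromen-8-yl]acetic acid
Conditions: KOH, EtOH/H2O, reflux; then 1 M HCl to pH 4 at 0 °C
Reagents that add atoms: potassium hydroxide, [K+].[OH-]; water, O
Why: Basic nitrile hydrolysis, to which the MOM acetal and the chromene are stable, should give the arylacetic acid after careful cold acidification.

Step 6
Reactants: 7 2-[5-(methoxymethoxy)-2,2-dimethyl-2H-chromen-8-yl]acetic acid; 8 (R)-4-benzyloxazolidin-2-one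
Product: 10 (R)-4-benzyl-3-{2-[5-(methoxymethoxy)-2,2-dimethyl-2H-chromen-8-yl]acetyl}oxazolidin-2-one, via mixed pivalic anhydride 9 (not isolated)
Conditions: PivCl, Et3N, THF, −20 °C; then 8, LiCl, 23 °C
Reagents that add atoms: none
Why: N-acylation of the oxazolidinone through the mixed pivalic anhydride (LiCl/Et3N variant) attaches the Evans auxiliary under conditions that spare the acid-labile groups.

Step 7
Reactants: 11 4-hydroxybenzaldehyde
Product: 12 4-hydroxy-3-(3-methylbut-2-en-1-yl)benzaldehyde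
Conditions: prenyl bromide, KOH (aq. 10%), 23 °C
Reagents that add atoms: 1-bromo-3-methylbut-2-ene (prenyl bromide), CC(C)=CCBr
Why: C-alkylation of an ambident phenoxide in water, where hydrogen bonding shields the oxygen; the para position is blocked and the two ortho carbons are equivalent, so only one C-prenyl isomer can form.

Step 8
Reactants: 12 4-hydroxy-3-(3-methylbut-2-en-1-yl)benzaldehyde
Product: 13 4-[(tert-butyldimethylsilyl)oxy]-3-(3-methylbut-2-en-1-yl)benzaldehyde
Conditions: TBSCl, imidazole, DMF, 23 °C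
Reagents that add atoms: tert-butyldimethylsilyl chloride (TBSCl), CC(C)(C)[Si](C)(C)Cl
Why: Silyl ether formation protects the phenol for the enolate alkylation and allows its selective release later.

Step 9
Reactants: 13 4-[(tert-butyldimethylsilyl)oxy]-3-(3-methylbut-2-en-1-yl)benzaldehyde
Product: 14 {4-[(tert-butyldimethylsilyl)oxy]-3-(3-methylbut-2-en-1-yl)phenyl}methanol
Conditions: NaBH4, MeOH, 0 °C
Reagents that add atoms: none
Why: Hydride reduction of the aldehyde with NaBH4 leaves the alkene and the aryl silyl ether untouched.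

Step 10
Reactants: 14 {4-[(tert-butyldimethylsilyl)oxy]-3-(3-methylbut-2-en-1-yl)phenyl}methanol
Product: 15 [4-(bromomethyl)-2-(3-methylbut-2-en-1-yl)phenoxy](tert-butyl)dimethylsilane
Conditions: CBr4, PPh3, CH2Cl2, 0 °C
Reagents that add atoms: tetrabromomethane, BrC(Br)(Br)Br
Why: Appel bromination converts the benzylic alcohol into the bromide under neutral conditions; the bromide is used at once.

Step 11
Reactants: 10 (R)-4-benzyl-3-{2-[5-(methoxymethoxy)-2,2-dimethyl-2H-chromen-8-yl]acetyl}oxazolidin-2-one; 15 [4-(bromomethyl)-2-(3-methylbut-2-en-1-yl)phenoxy](tert-butyl)dimethylsilane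
Product: 17 (R)-4-benzyl-3-[(2R)-3-{4-[(tert-butyldimethylsilyl)oxy]-3-(3-methylbut-2-en-1-yl)phenyl}-2-[5-(methoxymethoxy)-2,2-dimethyl-2H-chromen-8-yl]propanoyl]oxazolidin-2-one, via sodium Z-enolate 16 (not isolated)
Conditions: NaN(SiMe3)2, THF, −78 °C; then 15, −78 to −40 °C
Reagents that add atoms: none
Why: Evans asymmetric alkylation, in which the chelated Z-enolate is attacked by the benzylic bromide on the face opposite to the benzyl group of the (R)-auxiliary, which sets the future C3 as R.

Step 12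
Reactants: 17 (R)-4-benzyl-3-[(2R)-3-{4-[(tert-butyldimethylsilyl)oxy]-3-(3-methylbut-2-en-1-yl)phenyl}-2-[5-(methoxymethoxy)-2,2-dimethyl-2H-chromen-8-yl]propanoyl]oxazolidin-2-one
Product: 18 (2R)-3-{4-[(tert-butyldimethylsilyl)oxy]-3-(3-methylbut-2-en-1-yl)phenyl}-2-[5-(methoxymethoxy)-2,2-dimethyl-2H-chromen-8-yl]propan-1-ol
Conditions: LiBH4, THF, MeOH (2 equiv), 0 °C
Reagents that add atoms: none
Why: Reductive cleavage of the N-acyl oxazolidinone with LiBH4 should give the primary alcohol without epimerising the α-aryl centre and returns the auxiliary.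

Step 13
Reactants: 18 (2R)-3-{4-[(tert-butyldimethylsilyl)oxy]-3-(3-methylbut-2-en-1-yl)phenyl}-2-[5-(methoxymethoxy)-2,2-dimethyl-2H-chromen-8-yl]propan-1-ol
Product: 20 4-[(2R)-3-[(tert-butyldimethylsilyl)oxy]-2-[5-(methoxymethoxy)-2,2-dimethyl-2H-chromen-8-yl]propyl]-2-(3-methylbut-2-en-1-yl)phenol, via bis-silyl ether 19 (not isolated)
Conditions: TBSCl, imidazole, DMF, 23 °C; then MeOH, KHF2, 23 °C
Reagents that add atoms: tert-butyldimethylsilyl chloride (TBSCl), CC(C)(C)[Si](C)(C)Cl
Why: Silylation of the primary alcohol followed by KHF2, which cleaves aryl silyl ethers selectively over alkyl silyl ethers, leaves the phenol free and the side-chain oxygen masked.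

Step 14
Reactants: 20 4-[(2R)-3-[(tert-butyldimethylsilyl)oxy]-2-[5-(methoxymethoxy)-2,2-dimethyl-2H-chromen-8-yl]propyl]-2-(3-methylbut-2-en-1-yl)phenol
Product: 21 4-[(2R)-3-[(tert-butyldimethylsilyl)oxy]-2-[5-(methoxymethoxy)-2,2-dimethyl-2H-chromen-8-yl]propyl]-4-hydroxy-2-(3-methylbut-2-en-1-yl)cyclohexa-2,5-dien-1-one
Conditions: PhI(OAc)2 (1.1 equiv), MeCN/H2O (3:1), 0 °C
Reagents that add atoms: water, O
Why: Oxidative dearomatisation of a para-alkylphenol with the hypervalent iodine reagent PhI(OAc)2, in which the aryloxy-iodane is captured by water at the alkyl-bearing para carbon to give the p-quinol while the silyl ether keeps the side-chain oxygen from spirocyclising at C4a.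

Step 15
Reactants: 21 4-[(2R)-3-[(tert-butyldimethylsilyl)oxy]-2-[5-(methoxymethoxy)-2,2-dimethyl-2H-chromen-8-yl]propyl]-4-hydroxy-2-(3-methylbut-2-en-1-yl)cyclohexa-2,5-dien-1-one
Product: 24 (3R)-3-[5-(methoxymethoxy)-2,2-dimethyl-2H-chromen-8-yl]-6-(3-methylbut-2-en-1-yl)-3,4-dihydro-2H-chromen-7-ol, via dienone diol 22 (not isolated), via bicyclic hydroxy enone 23 (not isolated)
Conditions: TsOH·H2O (1 equiv), MeCN/H2O (20:1), 23 °C then 50 °C
Reagents that add atoms: none
Why: Aqueous acid first frees the C2 hydroxyl (22), which adds to C8a, the β-carbon of the unsubstituted enone arm of the protonated cyclohexa-2,5-dienone, in a 6-exo-trig oxa-Michael closure of the pyran ring that gives the cis-fused bicycle 23. Enolisation of the C7 ketone towards C8 then lets the tertiary C4a hydroxyl leave as water through a pentadienyl (arenium) cation, and loss of the C8a proton restores ring A, so that the net result is alkoxylation of the phenol ring meta to its hydroxyl. The closest known reaction types are the acid-catalysed intramolecular oxa-Michael addition of hydroxyalkyl p-quinols and the conjugate addition–dehydrative aromatisation of p-quinols and their ethers with heteroatom nucleophiles to meta-substituted phenols. No lasting stereocentre is made, since C4a and C8a both end as sp2 carbons, and C3 has no acidifying neighbour and keeps its R configuration. The step needs regioselectivity between the β-carbons C8a and C5, and the C6 prenyl group secures it by making the C5=C6 arm an α-substituted, more hindered and less electrophilic enone whose adduct would also give up the more substituted conjugated double bond. Warming is applied only after the conjugate addition, so that the cross-conjugated dienone is consumed before a competing 1,2-alkyl shift can set in.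

Step 16
Reactants: 24 (3R)-3-[5-(methoxymethoxy)-2,2-dimethyl-2H-chromen-8-yl]-6-(3-methylbut-2-en-1-yl)-3,4-dihydro-2H-chromen-7-ol
Product: 25 (3R)-3-(5-hydroxy-2,2-dimethyl-2H-chromen-8-yl)-6-(3-methylbut-2-en-1-yl)-3,4-dihydro-2H-chromen-7-ol
Conditions: HCl (2 M), MeOH, 40 °C
Reagents that add atoms: none
Why: Acid-catalysed acetal exchange with methanol removes the MOM ether under conditions commonly applied to prenylated phenols and should leave the prenyl and chromene double bonds intact.

**Compound list**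
1 | 2,4-dihydroxybenzaldehyde | O=Cc1ccc(O)cc1O | starting material
2 | 2-hydroxy-4-(methoxymethoxy)benzaldehyde | O=Cc1ccc(OCOC)cc1O | intermediate
3 | 4-(methoxymethoxy)-2-[(2-methylbut-3-yn-2-yl)oxy]benzaldehyde | O=Cc1ccc(OCOC)cc1OC(C)(C)C#C | intermediate
4 | 5-(methoxymethoxy)-2,2-dimethyl-2H-chromene-8-carbaldehyde | O=Cc1ccc(OCOC)c2c1OC(C)(C)C=C2 | intermediate
5 | N-{2-[5-(methoxymethoxy)-2,2-dimethyl-2H-chromen-8-yl]-1-[(4-methylphenyl)sulfonyl]ethenyl}formamide (alkene geometry not defined; present as its potassium salt) | O=CNC(=Cc1ccc(OCOC)c2c1OC(C)(C)C=C2)S(=O)(=O)c1ccc(C)cc1 | intermediate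
6 | 2-[5-(methoxymethoxy)-2,2-dimethyl-2H-chromen-8-yl]acetonitrile | N#CCc1ccc(OCOC)c2c1OC(C)(C)C=C2 | intermediate
7 | 2-[5-(methoxymethoxy)-2,2-dimethyl-2H-chromen-8-yl]acetic acid | OC(=O)Cc1ccc(OCOC)c2c1OC(C)(C)C=C2 | intermediate
8 | (R)-4-benzyloxazolidin-2-one | O=C1N[C@H](Cc2ccccc2)CO1 | starting material
9 | mixed anhydride of 7 with pivalic acid | CC(C)(C)C(=O)OC(=O)Cc1ccc(OCOC)c2c1OC(C)(C)C=C2 | intermediate
10 | (R)-4-benzyl-3-{2-[5-(methoxymethoxy)-2,2-dimethyl-2H-chromen-8-yl]acetyl}oxazolidin-2-one | O=C1OC[C@@H](Cc2ccccc2)N1C(=O)Cc1ccc(OCOC)c2c1OC(C)(C)C=C2 | intermediate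
11 | 4-hydroxybenzaldehyde | O=Cc1ccc(O)cc1 | starting material
12 | 4-hydroxy-3-(3-methylbut-2-en-1-yl)benzaldehyde | CC(C)=CCc1cc(C=O)ccc1O | intermediate
13 | 4-[(tert-butyldimethylsilyl)oxy]-3-(3-methylbut-2-en-1-yl)benzaldehyde | CC(C)=CCc1cc(C=O)ccc1O[Si](C)(C)C(C)(C)C | intermediate
14 | {4-[(tert-butyldimethylsilyl)oxy]-3-(3-methylbut-2-en-1-yl)phenyl}methanol | CC(C)=CCc1cc(CO)ccc1O[Si](C)(C)C(C)(C)C | intermediate
15 | [4-(bromomethyl)-2-(3-methylbut-2-en-1-yl)phenoxy](tert-butyl)dimethylsilane | CC(C)=CCc1cc(CBr)ccc1O[Si](C)(C)C(C)(C)C | intermediate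
16 | sodium (Z)-enolate of 10 | [Na+].[O-]/C(=C\c1ccc(OCOC)c2c1OC(C)(C)C=C2)N1C(=O)OC[C@H]1Cc1ccccc1 | intermediate
17 | (R)-4-benzyl-3-[(2R)-3-{4-[(tert-butyldimethylsilyl)oxy]-3-(3-methylbut-2-en-1-yl)phenyl}-2-[5-(methoxymethoxy)-2,2-dimethyl-2H-chromen-8-yl]propanoyl]oxazolidin-2-one | O=C1OC[C@@H](Cc2ccccc2)N1C(=O)[C@H](Cc1ccc(O[Si](C)(C)C(C)(C)C)c(CC=C(C)C)c1)c1ccc(OCOC)c2c1OC(C)(C)C=C2 | intermediate
18 | (2R)-3-{4-[(tert-butyldimethylsilyl)oxy]-3-(3-methylbut-2-en-1-yl)phenyl}-2-[5-(methoxymethoxy)-2,2-dimethyl-2H-chromen-8-yl]propan-1-ol | OC[C@H](Cc1ccc(O[Si](C)(C)C(C)(C)C)c(CC=C(C)C)c1)c1ccc(OCOC)c2c1OC(C)(C)C=C2 | intermediate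
19 | bis(tert-butyldimethylsilyl) ether of 18 (aryl and primary alkyl oxygen, 2R) | CC(C)(C)[Si](C)(C)OC[C@H](Cc1ccc(O[Si](C)(C)C(C)(C)C)c(CC=C(C)C)c1)c1ccc(OCOC)c2c1OC(C)(C)C=C2 | intermediate
20 | 4-[(2R)-3-[(tert-butyldimethylsilyl)oxy]-2-[5-(methoxymethoxy)-2,2-dimethyl-2H-chromen-8-yl]propyl]-2-(3-methylbut-2-en-1-yl)phenol | CC(C)(C)[Si](C)(C)OC[C@H](Cc1ccc(O)c(CC=C(C)C)c1)c1ccc(OCOC)c2c1OC(C)(C)C=C2 | intermediate
21 | 4-[(2R)-3-[(tert-butyldimethylsilyl)oxy]-2-[5-(methoxymethoxy)-2,2-dimethyl-2H-chromen-8-yl]propyl]-4-hydroxy-2-(3-methylbut-2-en-1-yl)cyclohexa-2,5-dien-1-one (both epimers at the quaternary carbon) | CC(C)(C)[Si](C)(C)OC[C@H](CC1(O)C=CC(=O)C(CC=C(C)C)=C1)c1ccc(OCOC)c2c1OC(C)(C)C=C2 | intermediate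
22 | 4-hydroxy-4-[(2R)-3-hydroxy-2-[5-(methoxymethoxy)-2,2-dimethyl-2H-chromen-8-yl]propyl]-2-(3-methylbut-2-en-1-yl)cyclohexa-2,5-dien-1-one (both epimers at the quaternary carbon) | OC[C@H](CC1(O)C=CC(=O)C(CC=C(C)C)=C1)c1ccc(OCOC)c2c1OC(C)(C)C=C2 | intermediate
23 | (3R)-4a-hydroxy-3-[5-(methoxymethoxy)-2,2-dimethyl-2H-chromen-8-yl]-6-(3-methylbut-2-en-1-yl)-2,3,4,4a,8,8a-hexahydro-7H-chromen-7-one (cis ring fusion, both fusion epimers) | CC(C)=CCC1=CC2(O)C[C@H](c3ccc(OCOC)c4c3OC(C)(C)C=C4)COC2CC1=O | intermediate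
24 | (3R)-3-[5-(methoxymethoxy)-2,2-dimethyl-2H-chromen-8-yl]-6-(3-methylbut-2-en-1-yl)-3,4-dihydro-2H-chromen-7-ol | CC(C)=CCc1cc2c(cc1O)OC[C@@H](c1ccc(OCOC)c3c1OC(C)(C)C=C3)C2 | intermediate
25 | (3R)-3-(5-hydroxy-2,2-dimethyl-2H-chromen-8-yl)-6-(3-methylbut-2-en-1-yl)-3,4-dihydro-2H-chromen-7-ol | CC(C)=CCc1cc2c(cc1O)OC[C@@H](c1ccc(O)c3c1OC(C)(C)C=C3)C2 | target

**Totals**
Total step count: 16. Longest linear sequence: 12 steps (steps 1–6 and 11–16, from 2,4-dihydroxybenzaldehyde); the ring A branch (steps 7–10) has 4 steps.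

**Steps most likely to fail**

Step 15. The conjugate addition may go to the prenyl-bearing enone arm (C5), the protonated dienone may undergo a 1,2-alkyl shift, aromatisation may stall at the bicyclic stage, or the acid may close the prenyl group onto the C7 hydroxyl. Fallback: the events are separated and taken out of Brønsted-acid control. From p-quinol 21, n-Bu4NF in THF at 0 °C removes the silyl group, and the alkoxide should close under kinetic control on the unsubstituted enone arm, so that bicyclic hydroxy enone 23 is isolated. Dehydration of its tertiary ring-fusion alcohol with Burgess reagent (methyl N-(triethylammoniosulfonyl)carbamate, benzene, 50 °C), followed by tautomerisation of the resulting dienone, returns to the route at 24.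

Step 14. The aryloxy-iodane may be captured at the prenyl-bearing ortho carbon instead of C4a, or the hypervalent iodine reagent may attack the electron-rich chromene or prenyl double bonds. Fallback: the dearomatisation is changed from a two-electron iodine oxidation to a singlet-oxygen cycloaddition on the phenoxide, which reacts far faster with singlet oxygen than a trisubstituted alkene does. From phenol 20, 2KHSO5·KHSO4·K2SO4 and NaHCO3 in MeCN/H2O at 23 °C should give 4-hydroperoxy-4-[(2R)-3-[(tert-butyldimethylsilyl)oxy]-2-[5-(methoxymethoxy)-2,2-dimethyl-2H-chromen-8-yl]propyl]-2-(3-methylbut-2-en-1-yl)cyclohexa-2,5-dien-1-one F1, which Me2S reduces to 21.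

Step 7. O-alkylation and double alkylation compete with mono C-alkylation of the phenoxide. Fallback: the prenyl group is delivered by sigmatropic rearrangement instead. From 11, 3-chloro-3-methylbut-1-yne with K2CO3, KI and CuI in acetone gives 4-[(2-methylbut-3-yn-2-yl)oxy]benzaldehyde F2. Semihydrogenation (H2, Pd/CaCO3 poisoned with Pb(OAc)2, quinoline, EtOAc) gives 4-[(2-methylbut-3-en-2-yl)oxy]benzaldehyde F3. Aromatic Claisen rearrangement of F3 (N,N-diethylaniline, 130 °C), for which the para position is blocked, returns to the route at 12.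

**Further compounds**
F0 | step 15 | none | none
F1 | step 14 | 4-hydroperoxy-4-[(2R)-3-[(tert-butyldimethylsilyl)oxy]-2-[5-(methoxymethoxy)-2,2-dimethyl-2H-chromen-8-yl]propyl]-2-(3-methylbut-2-en-1-yl)cyclohexa-2,5-dien-1-one | CC(C)(C)[Si](C)(C)OC[C@H](CC1(OO)C=CC(=O)C(CC=C(C)C)=C1)c1ccc(OCOC)c2c1OC(C)(C)C=C2
F2 | step 7 | 4-[(2-methylbut-3-yn-2-yl)oxy]benzaldehyde | O=Cc1ccc(OC(C)(C)C#C)cc1
F3 | step 7 | 4-[(2-methylbut-3-en-2-yl)oxy]benzaldehyde | O=Cc1ccc(OC(C)(C)C=C)cc1
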